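**Retrosynthetic overview**
1. Rigidin B 12 ⇐ its bis(benzyl ether) 11; the two phenols are unmasked last by hydrogenolysis.
2. The pyrimidine-2,4-dione ring (formed second) ⇐ 2-aminopyrrole-3-carboxamide 9 plus one carbonyl carbon from oxalyl chloride.
3. The pyrrole ring (formed first) ⇐ a three-component domino of N-phenacyl methanesulfonamide 3, aldehyde 4 and cyanoacetamide 5.
4. 3 ⇐ phenacyl bromide 1 + methanesulfonamide 2.

Assumption: rigidin B has no stereocentre (it is achiral), so no stereocontrol is needed; bromoketone 1 is taken as a catalogue compound.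

**Route**

Step 1
Reactants: 1 2-bromo-1-[4-(benzyloxy)-3-methoxyphenyl]ethan-1-one; 2 methanesulfonamide
Product: 3 N-{2-[4-(benzyloxy)-3-methoxyphenyl]-2-oxoethyl}methanesulfonamide
Conditions: 2 (3 equiv), K2CO3 (1 equiv), acetone, rt
Reagents that add atoms: none
Why: SN2 N-alkylation of the sulfonamide anion by the reactive phenacyl bromide, with excess sulfonamide suppressing double alkylation.

Step 2
Reactants: 3 N-{2-[4-(benzyloxy)-3-methoxyphenyl]-2-oxoethyl}methanesulfonamide; 4 4-(benzyloxy)benzaldehyde; 5 2-cyanoacetamide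
Product: 9 2-amino-5-[4-(benzyloxy)-3-methoxybenzoyl]-4-[4-(benzyloxy)phenyl]-1H-pyrrole-3-carboxamide, via Knoevenagel acrylamide 6 (not isolated), via Michael adduct 7 (not isolated), via N-mesyl aminopyrroline 8 (not isolated)
Conditions: K2CO3 (1 equiv), EtOH, reflux
Reagents that add atoms: none
Why: A domino Knoevenagel condensation, Michael addition of the ketone α-carbon of 3, 5-exo-dig addition of the sulfonamide nitrogen to the nitrile and E1cB loss of methanesulfinate gives the aromatic 2-aminopyrrole, so the transient sp3 centres of 7 and 8 are erased.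

Step 3
Reactants: 9 2-amino-5-[4-(benzyloxy)-3-methoxybenzoyl]-4-[4-(benzyloxy)phenyl]-1H-pyrrole-3-carboxamide
Product: 11 6-[4-(benzyloxy)-3-methoxybenzoyl]-5-[4-(benzyloxy)phenyl]-1H-pyrrolo[2,3-d]pyrimidine-2,4(3H,7H)-dione, via acyl isocyanate 10 (not isolated)
Conditions: (COCl)2 (1.5 equiv), diglyme, rt then 120 °C
Reagents that add atoms: oxalyl chloride, O=C(Cl)C(=O)Cl
Why: Oxalyl chloride converts the primary carboxamide into an acyl isocyanate (Speziale reaction) that is trapped by the neighbouring 2-amino group in a 6-membered cyclocarbonylation, while the benzyl ethers and the diaryl ketone are inert to the acid chloride.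

Step 4
Reactants: 11 6-[4-(benzyloxy)-3-methoxybenzoyl]-5-[4-(benzyloxy)phenyl]-1H-pyrrolo[2,3-d]pyrimidine-2,4(3H,7H)-dione
Product: 12 rigidin B, 6-(4-hydroxy-3-methoxybenzoyl)-5-(4-hydroxyphenyl)-1H-pyrrolo[2,3-d]pyrimidine-2,4(3H,7H)-dione
Conditions: H2 (1 atm), 10% Pd/C, DMF–MeOH, rt
Reagents that add atoms: none
Why: Catalytic hydrogenolysis cleaves both benzyl aryl ethers, while the aroyl C=O is a vinylogous amide of the pyrrole and, like the aromatic core and the methyl ether, is not reduced under these conditions.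

**Compound list**
1 | 2-bromo-1-[4-(benzyloxy)-3-methoxyphenyl]ethan-1-one | COc1cc(C(=O)CBr)ccc1OCc1ccccc1 | starting material
2 | methanesulfonamide | CS(N)(=O)=O | starting material
3 | N-{2-[4-(benzyloxy)-3-methoxyphenyl]-2-oxoethyl}methanesulfonamide | COc1cc(C(=O)CNS(C)(=O)=O)ccc1OCc1ccccc1 | intermediate
4 | 4-(benzyloxy)benzaldehyde | O=Cc1ccc(OCc2ccccc2)cc1 | starting material
5 | 2-cyanoacetamide | N#CCC(N)=O | starting material
6 | (E)-3-[4-(benzyloxy)phenyl]-2-cyanoprop-2-enamide | N#C/C(C(N)=O)=C\c1ccc(OCc2ccccc2)cc1 | intermediate (not isolated)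
7 | 5-[4-(benzyloxy)-3-methoxyphenyl]-3-[4-(benzyloxy)phenyl]-2-cyano-4-(methanesulfonamido)-5-oxopentanamide, diastereomer mixture, racemic | COc1cc(C(=O)C(NS(C)(=O)=O)C(c2ccc(OCc3ccccc3)cc2)C(C#N)C(N)=O)ccc1OCc1ccccc1 | intermediate (not isolated)
8 | 2-amino-5-[4-(benzyloxy)-3-methoxybenzoyl]-4-[4-(benzyloxy)phenyl]-1-(methylsulfonyl)-4,5-dihydro-1H-pyrrole-3-carboxamide, racemic | COc1cc(C(=O)C2C(c3ccc(OCc4ccccc4)cc3)C(C(N)=O)=C(N)N2S(C)(=O)=O)ccc1OCc1ccccc1 | intermediate (not isolated)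
9 | 2-amino-5-[4-(benzyloxy)-3-methoxybenzoyl]-4-[4-(benzyloxy)phenyl]-1H-pyrrole-3-carboxamide | COc1cc(C(=O)c2[nH]c(N)c(C(N)=O)c2-c2ccc(OCc3ccccc3)cc2)ccc1OCc1ccccc1 | intermediate
10 | 2-amino-5-[4-(benzyloxy)-3-methoxybenzoyl]-4-[4-(benzyloxy)phenyl]-1H-pyrrole-3-carbonyl isocyanate | COc1cc(C(=O)c2[nH]c(N)c(C(=O)N=C=O)c2-c2ccc(OCc3ccccc3)cc2)ccc1OCc1ccccc1 | intermediate (not isolated)
11 | 6-[4-(benzyloxy)-3-methoxybenzoyl]-5-[4-(benzyloxy)phenyl]-1H-pyrrolo[2,3-d]pyrimidine-2,4(3H,7H)-dione | COc1cc(C(=O)c2[nH]c3[nH]c(=O)[nH]c(=O)c3c2-c2ccc(OCc3ccccc3)cc2)ccc1OCc1ccccc1 | intermediate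
12 | rigidin B, 6-(4-hydroxy-3-methoxybenzoyl)-5-(4-hydroxyphenyl)-1H-pyrrolo[2,3-d]pyrimidine-2,4(3H,7H)-dione | COc1cc(C(=O)c2[nH]c3[nH]c(=O)[nH]c(=O)c3c2-c2ccc(O)cc2)ccc1O | target

**Totals**
Total step count: 4. Longest linear sequence: 4 steps (1 → 3 → 9 → 11 → 12).

**Steps most likely to fail, with fallbacks**

Step 2 (three-component pyrrole synthesis). The risk is that the reaction stalls at 6, or that the Michael adduct cyclises through the ketone rather than through nitrogen. The fallback sets out from 3 (with 4) and swaps the cyano component for the more acidic malononitrile (N#CCC#N; K2CO3 or Et3N, EtOH, reflux). The same domino then gives 2-amino-5-[4-(benzyloxy)-3-methoxybenzoyl]-4-[4-(benzyloxy)phenyl]-1H-pyrrole-3-carbonitrile F1. Radziszewski hydration of the nitrile (30% H2O2, K2CO3, DMSO, rt) converts F1 into the carboxamide and comes back to the route at 9.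

Step 3 (oxalyl chloride cyclocarbonylation). The risk is acylation at the wrong nitrogen, oxamide by-products, or partial benzyl ether cleavage by hot HCl. The fallback sets out from 9 and builds the ring in two base-mediated stages. Ethyl chloroformate (CCOC(=O)Cl) in pyridine at 0 °C to rt gives ethyl N-{5-[4-(benzyloxy)-3-methoxybenzoyl]-4-[4-(benzyloxy)phenyl]-3-carbamoyl-1H-pyrrol-2-yl}carbamate F2. NaOEt in EtOH at reflux then closes the ring by attack of the carboxamide nitrogen on the carbamate with loss of ethanol, coming back to the route at 11.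

Step 4 (hydrogenolysis of 11). The risk is the very low solubility of the deazaxanthine 11, catalyst poisoning by sulfur traces, or over-reduction of the ketone. The fallback sets out from 9 and reverses the order of deprotection and annulation. Hydrogenolysis of the soluble pyrrole 9 (H2, 10% Pd/C, THF–MeOH, rt) gives 2-amino-5-(4-hydroxy-3-methoxybenzoyl)-4-(4-hydroxyphenyl)-1H-pyrrole-3-carboxamide F3. A urea melt (NC(N)=O, excess, 190 °C) carbamoylates the 2-amino group to give 5-(4-hydroxy-3-methoxybenzoyl)-4-(4-hydroxyphenyl)-2-ureido-1H-pyrrole-3-carboxamide F4, which is not isolated and cyclises in the melt with loss of ammonia. A dilute aqueous NaOH wash followed by acidification removes any phenol carbamates, and the sequence comes back to the route at 12.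

**Further compounds**
F1 | step 2 | 2-amino-5-[4-(benzyloxy)-3-methoxybenzoyl]-4-[4-(benzyloxy)phenyl]-1H-pyrrole-3-carbonitrile | COc1cc(C(=O)c2[nH]c(N)c(C#N)c2-c2ccc(OCc3ccccc3)cc2)ccc1OCc1ccccc1
F2 | step 3 | ethyl N-{5-[4-(benzyloxy)-3-methoxybenzoyl]-4-[4-(benzyloxy)phenyl]-3-carbamoyl-1H-pyrrol-2-yl}carbamate | CCOC(=O)Nc1[nH]c(C(=O)c2ccc(OCc3ccccc3)c(OC)c2)c(-c2ccc(OCc3ccccc3)cc2)c1C(N)=O
F3 | step 4 | 2-amino-5-(4-hydroxy-3-methoxybenzoyl)-4-(4-hydroxyphenyl)-1H-pyrrole-3-carboxamide | COc1cc(C(=O)c2[nH]c(N)c(C(N)=O)c2-c2ccc(O)cc2)ccc1O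
F4 | step 4 | 5-(4-hydroxy-3-methoxybenzoyl)-4-(4-hydroxyphenyl)-2-ureido-1H-pyrrole-3-carboxamide | COc1cc(C(=O)c2[nH]c(NC(N)=O)c(C(N)=O)c2-c2ccc(O)cc2)ccc1O
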